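## Structural features

The target is a β-resorcylic acid: a benzene ring with a carboxyl group at C1, hydroxyl groups at C2 and C4, hydrogens at C3 and C5, and an unbranched fifteen-carbon chain at C6. The chain is joined to the ring through seven methylene groups (C1'–C7'), followed by a Z double bond (C8'=C9'), the acetate-bearing carbon C10' of R configuration and an n-pentyl end. C10' is the only stereocentre and has no stereogenic neighbour, but it is allylic to the Z alkene, so acid, Lewis acids and palladium can ionise or transpose its C–O bond. The fragile groups are the allylic acetate (base- and nucleophile-labile, liable to solvolysis and [3,3] shift), the Z alkene (no hydrogenation or isomerising conditions once it exists) and the acid, which decarboxylates easily when hot and acidic because both hydroxyl groups activate C1. The skeleton is simple; the real difficulty is the order of events: the carboxyl group must go to C1 and not C3, and the molecule must end with exactly one acyl group, on the least reactive of three hydroxyl groups, beside a free acid. The key step exploits the all-meta pattern of the ring: the triad C2(O)–C3(H)–C4(O) is a ketene carbonyl carbon joined to the two carbons of an ynol ether, and C5–C6(chain)–C1 are the olefinic CH, the alkyl-bearing carbon and the methylene of a 3-alkylcyclobutenone.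

## Logic of the disconnections

**24 ⇒ 23.** The two aryl O–acetyl bonds are added back. No reagent acylates the hindered secondary allylic alcohol in preference to two phenols, but aryl acetates are far better acyl donors than an alkyl acetate, so the selectivity is taken in a deacylation. This turns a hard selective acylation into an exhaustive one. The forward solvolysis must be neutral and cold so that the allylic acetate, the Z alkene and the acid survive.

**23 ⇒ 21.** All three O–acetyl bonds are cut. The precursor carries no acetate, so the strongly basic carboxylation can come before it. The forward step must acylate C10'–O without touching the C–O bond and must return the carboxyl group as the free acid.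

**21 ⇒ 20.** The C1–carboxyl bond is cut. C1 is ortho to one hydroxyl and para to the other, the position where a magnesium phenoxide delivers a carboxyl group and holds it as a chelate. In 20, C1 and C5 are equivalent by symmetry, so only C3 competes. The forward step must avoid C3, tolerate the free allylic alcohol and be worked up without decarboxylation.

**20 ⇒ 19.** The three O–Si bonds are restored. This adds nothing to the skeleton but connects the symmetric triol to what the annulation delivers (one free phenol, one aryl silyl ether) and to what the chain needs through the organometallic steps (an alkyl silyl ether). One fluoride treatment must remove all three.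

**19 ⇒ 10 + 14.** The bonds C2–C3 and C4–C5 are cut; C1–C2 is broken and re-formed within the same cascade. The arene disappears, leaving a four-membered enone that already carries the finished chain and a two-carbon ynol ether. The forward step must be thermal and neutral, and its regiochemistry must follow from the polarisation of 14.

**14 ⇒ 11.** The O–Si bond and the C–O bond are cut. The oxygen is put on 11 by peroxide oxidation of its acetylide and the resulting ynolate is silylated on oxygen. The forward step needs cold handling of the monolithium acetylide and a bulky, hard silylating agent so that oxygen and not carbon is silylated.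

**10 ⇒ 6 + 7.** The bond between C1' and the ring carbon is cut. 7 is a vinylogous ester, so a carbon nucleophile adds to its carbonyl and acid transposes the carbonyl. The four-membered ring is bought and the chain becomes a primary bromide. This demands a silyl ether, not an acetate, at C10', an acid treatment mild enough for that ether, and a Z alkene that is already in place, because nothing can be hydrogenated once the enone exists.

**6 ⇒ 5.** The two C–H bonds at C8' and C9' are removed, giving the alkyne. Syn delivery of hydrogen sets the Z geometry, and the alkyne is the handle for the C–C bond below. The forward step must stop at the alkene and leave C–Br intact.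

**5 ⇒ 2 + 3.** The sp–sp3 bond C7'–C8' is cut. The stereocentre is then bought together with a terminal alkyne, and 3 supplies the seven methylenes plus the second leaving group. The forward step must alkylate only once, which an excess of 3 secures.

**2 ⇒ 1.** The O–Si bond is cut. The silyl group protects the hydroxyl through the organolithium and Grignard steps; 1 is the commercial source of the R configuration at C10'.

## Other disconnections considered

Alternative 1: The ring of 2-(trimethylsilyl)ethyl 2-[(8Z,10R)-10-acetoxypentadec-8-en-1-yl]-4,6-dihydroxybenzoate A1 is cut at C1–C2 and C5–C6. This gives the chain ynoate A2 (C1 and C6, with carboxyl and chain attached) and the dioxinone-derived silyl dienol ether A3 (C2–C5 with both oxygens). The forward step is a thermal [4+2] cycloaddition, followed by loss of the ketal bridge as a ketone, which aromatises the ring.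
- In its favour: the carboxyl carbon arrives as an ester in an unambiguous position, both phenols are born free, and the acetate can be in place before the ring is made. The last step is only fluoride cleavage of the silylethyl ester. On carboxyl placement and on the end game this is better than the chosen plan, which needs a site-selective carboxylation and a peracetylation/selective deacetylation.
- Against it: a β-alkyl ynoate is a weak dienophile. The temperatures it needs are those at which A3 fragments and at which an allylic acetate can undergo a [3,3] shift, transposing the oxygen and losing the stereocentre. A2 also needs a second alkyne unit, installed after the Z alkene and in the presence of a base-labile acetate or a group to be exchanged for it.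
- Comparison: both plans are pericyclic and take their regiochemistry from polarity matching. The chosen plan uses a far more reactive pair (ketene and ynol ether) at 80–110 °C on a substrate holding only robust silyl ethers. Step counts are about equal.

Alternative 2: The ring is kept and the two bonds to its substituents, C6–C1' and C1–carboxyl, are cut. Fluoride releases 3,5-bis(methoxymethoxy)benzyne A6 from the silyl triflate A5. The enolate of the chain-bearing diallyl malonate A7 adds to the aryne carbon remote from the flanking alkoxy group, and the aryl anion attacks an ester carbonyl. Fragmentation gives allyl 2-[(9Z,11R)-1-(allyloxy)-11-(tert-butyldimethylsilyloxy)-1-oxohexadec-9-en-2-yl]-4,6-bis(methoxymethoxy)benzoate A4.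
- In its favour: no ring has to be built, and chain and carboxyl are placed ortho to each other in one polar step with regiochemistry fixed by the alkoxy group. On carboxyl placement it is the equal of Alternative 1 and better than the chosen plan. It is as convergent as the chosen plan.
- Against it: insertion is best for unsubstituted malonates; with the α-alkylated A7, proton transfer and simple arylation should compete. A4 carries a surplus ester on the benzylic carbon. Its removal (deallylation with a zerovalent palladium catalyst, then decarboxylation of an arylacetic acid) needs heat, while the ring carboxyl that must stay is the more labile one once the phenols are free. Acetal cleavage needs acid next to an ionisable allylic oxygen, and A5 itself takes several steps.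
- Comparison: the mechanism is ionic rather than pericyclic, the chain fragment is one carbon shorter because the benzylic carbon comes from the malonate, and the end game is longer (five or more operations, with the same acetate problem at the end). Step economy is poorer than in the chosen plan.

Alternative 3: The ring is unfolded at C1–C6 to the linear diketo-dioxinone A9. A tertiary amine enolises A9, dioxinone C5 adds to the chain-bearing ketone, and dehydration aromatises to 7-hydroxy-2,2-dimethyl-5-[(8Z,10R)-10-(tert-butyldimethylsilyloxy)pentadec-8-en-1-yl]-4H-1,3-benzodioxin-4-one A8.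
- In its favour: the ring closure is mild and biomimetic, the carboxyl is built in and masked, and its position is beyond doubt. For the ring-forming step this is at least the equal of the chosen plan, and for carboxyl placement it is better.
- Against it: A9 is a sensitive triketide equivalent that would be used crude, and it needs several steps from the chain acid (available from 8 and carbon dioxide). The masked acid must be opened with hot hydroxide, which no acetate survives, so the acetate still comes last by the same peracetylation and selective deacylation. Hot base also risks decarboxylation.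
- Comparison: the end game is no shorter and the total step count is about equal. All six ring carbons must be assembled as one chain, whereas the chosen plan brings them as two small reagents and closes the ring under neutral conditions.

The chosen plan is kept because it has the shortest chain assembly from the chiral pool and a neutral, regiodefined ring construction. Its accepted weaknesses are a late carboxylation and an uncommon alkyne.

Key step: step 6

Remark: ring atoms are numbered C1 (carboxyl-bearing) to C6 (chain-bearing) and chain atoms C1'–C15'. Commercial (R)-oct-1-yn-3-ol of high enantiomeric purity is assumed, since its stereocentre is carried through unchanged.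

## Route

Step 1
Reactants: 1 (R)-oct-1-yn-3-ol
Product: 2 (R)-3-(tert-butyldimethylsilyloxy)oct-1-yne
Conditions: TBSCl, imidazole, CH2Cl2, 0 °C → rt
Reagents that add atoms: tert-butyldimethylsilyl chloride, CC(C)(C)[Si](C)(C)Cl
Why: Imidazole-mediated O-silylation of a secondary propargylic alcohol; the C–O bond is not touched, so C10' keeps its R configuration.

Step 2
Reactants: 2 (R)-3-(tert-butyldimethylsilyloxy)oct-1-yne; 3 1,7-dibromoheptane
Product: 5 (R)-1-bromo-10-(tert-butyldimethylsilyloxy)pentadec-8-yne, via lithium acetylide 4 (not isolated)
Conditions: n-BuLi, THF, −78 °C; then 3 (4 equiv), DMPU, −78 °C → rt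
Reagents that add atoms: none
Why: Acetylide alkylation: the terminal alkyne is deprotonated cleanly and 4 displaces a primary bromide by SN2 in the presence of a dipolar cosolvent; the excess of 3 (recovered afterwards) keeps double alkylation low and the propargylic C–H is not touched.

Step 3
Reactants: 5 (R)-1-bromo-10-(tert-butyldimethylsilyloxy)pentadec-8-yne
Product: 6 (8Z,10R)-1-bromo-10-(tert-butyldimethylsilyloxy)pentadec-8-ene
Conditions: H2 (1 atm), Pd/CaCO3 poisoned with Pb(OAc)2 (Lindlar catalyst), quinoline, hexane/EtOAc, rt
Reagents that add atoms: none
Why: Lindlar semi-hydrogenation delivers both hydrogens syn from the catalyst surface and so should give the Z alkene; quinoline and control of hydrogen uptake prevent over-reduction, and the primary bromide and silyl ether are inert.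

Step 4
Reactants: 6 (8Z,10R)-1-bromo-10-(tert-butyldimethylsilyloxy)pentadec-8-ene; 7 3-ethoxycyclobut-2-en-1-one
Product: 10 3-[(8Z,10R)-10-(tert-butyldimethylsilyloxy)pentadec-8-en-1-yl]cyclobut-2-en-1-one, via Grignard reagent 8 (not isolated), via ethoxycyclobutenol adduct 9 (not isolated)
Conditions: Mg, I2 (cat.), THF, 45 °C; then 7, THF, −78 → 0 °C; then 1 M HCl, 0 °C
Reagents that add atoms: water, O
Why: Grignard 1,2-addition to the vinylogous ester 7, then acid hydrolysis of the enol ether with loss of water (carbonyl transposition), is the standard entry to 3-alkylcyclobutenones; the tertiary allylic alcohol 9 collapses within minutes in cold dilute acid, which should leave the secondary silyl ether and the Z-allylic system intact.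

Step 5
Reactants: 11 acetylene
Product: 14 (triisopropylsilyloxy)ethyne, via lithium acetylide 12 (not isolated), via lithium ethynolate 13 (not isolated)
Conditions: n-BuLi, THF, −78 °C (acetylene in excess); t-BuOOLi [from t-BuOOH and LiN(SiMe3)2], −78 → −10 °C; i-Pr3SiOTf, −78 → 0 °C
Reagents that add atoms: tert-butyl hydroperoxide, CC(C)(C)OO; triisopropylsilyl trifluoromethanesulfonate, CC(C)[Si](OS(=O)(=O)C(F)(F)F)(C(C)C)C(C)C
Why: Oxidation of a lithium acetylide by lithium tert-butyl peroxide (carbon attacks peroxide oxygen) gives the ynolate, and bulky, hard silyl triflates silylate ynolates on oxygen to give distillable triisopropylsilyl ynol ethers; excess acetylene and low temperature hold back disproportionation to the dilithium species.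

Step 6
Reactants: 10 3-[(8Z,10R)-10-(tert-butyldimethylsilyloxy)pentadec-8-en-1-yl]cyclobut-2-en-1-one; 14 (triisopropylsilyloxy)ethyne
Product: 19 3-[(8Z,10R)-10-(tert-butyldimethylsilyloxy)pentadec-8-en-1-yl]-5-(triisopropylsilyloxy)phenol, via vinylketene 15 (not isolated), via vinylcyclobutenone 16 (not isolated), via dienylketene 17 (not isolated), via cyclohexadienone 18 (not isolated)
Conditions: 14 (1.8 equiv), toluene, 80 °C then 110 °C, argon, sealed tube
Reagents that add atoms: none
Why: Danheiser benzannulation, a pericyclic cascade: at about 80 °C 10 opens by thermal conrotatory 4π electrocyclic cleavage of the bond between its carbonyl and methylene carbons to vinylketene 15. The ketene carbon of 15 bonds to the unsubstituted, nucleophilic carbon of the polarised ynol ether 14 and the ketene α-carbon to the oxygen-bearing one ([2+2] cycloaddition), forming C2–C3 and C4–C5 and giving 16. Reversible 4π opening of 16 leads to dienylketene 17, and the benzene ring is closed by a thermal disrotatory 6π electrocyclisation between the ketene carbon and the terminal methylene (re-forming C1–C2), after which cyclohexadienone 18 tautomerises irreversibly to 19. The closest known reaction type is the annulation of 3-alkylcyclobutenones with 1-(trialkylsilyloxy)alk-1-ynes to resorcinol monosilyl ethers, of which the terminal ynol ether is a less hindered member. No stereocentre is created (the sp3 ring carbon of 16 becomes aromatic), and C10' with its Z alkene is remote and inert to neutral heating. The selectivity needed is regiochemical and is secured by the polarity match of the electrophilic ketene carbon with the nucleophilic β-carbon of the ynol ether, which puts the two oxygens meta to each other and to the chain and leaves the ketene-derived oxygen as the free hydroxyl. Because the opening of 16 is reversible, material drains through the isomer of 17 whose ketene and vinyl termini are cis, the only one able to cyclise, and the excess of 14 keeps 15 from being intercepted by phenol already formed.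

Step 7
Reactants: 19 3-[(8Z,10R)-10-(tert-butyldimethylsilyloxy)pentadec-8-en-1-yl]-5-(triisopropylsilyloxy)phenol
Product: 20 5-[(8Z,10R)-10-hydroxypentadec-8-en-1-yl]benzene-1,3-diol
Conditions: n-Bu4NF (3.5 equiv), degassed THF, 0 °C → rt; aq. NH4Cl
Reagents that add atoms: none
Why: Fluoride-mediated desilylation (Si–F bond formation); the aryl silyl ether should go within minutes and the secondary allylic one within hours, and nothing else in the molecule is sensitive to fluoride or mild base.

Step 8
Reactants: 20 5-[(8Z,10R)-10-hydroxypentadec-8-en-1-yl]benzene-1,3-diol
Product: 21 2,4-dihydroxy-6-[(8Z,10R)-10-hydroxypentadec-8-en-1-yl]benzoic acid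
Conditions: CH3OMgOCO2CH3 (2 M in DMF, excess), 120 °C, N2 sweep; then ice-cold 1 M HCl, EtOAc
Reagents that add atoms: methyl magnesium carbonate CH3OMgOCO2CH3, COC(=O)O[Mg]OC
Why: Carboxylation of a phenol with methyl magnesium carbonate: the magnesium phenoxide is carboxylated ortho to oxygen and the equilibrium is drawn to the product by its magnesium salicylate chelate while methanol is swept out; in 5-alkylresorcinols this reagent normally attacks the position ortho to one and para to the other hydroxyl (C1, equivalent to C5 by symmetry) rather than C3, and cold acidification avoids decarboxylation.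

Step 9
Reactants: 21 2,4-dihydroxy-6-[(8Z,10R)-10-hydroxypentadec-8-en-1-yl]benzoic acid
Product: 23 2,4-diacetoxy-6-[(8Z,10R)-10-acetoxypentadec-8-en-1-yl]benzoic acid, via mixed anhydride 22 (not isolated)
Conditions: Ac2O, pyridine, DMAP (cat.), CH2Cl2, 0 °C → rt; then H2O/THF, rt
Reagents that add atoms: acetic anhydride, CC(=O)OC(C)=O
Why: Exhaustive DMAP-catalysed O-acetylation; acylation at oxygen leaves the C10' configuration untouched, and the acetic mixed anhydride 22 formed at the carboxyl group is hydrolysed at its unhindered acetyl carbonyl by the water quench.

Step 10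
Reactants: 23 2,4-diacetoxy-6-[(8Z,10R)-10-acetoxypentadec-8-en-1-yl]benzoic acid
Product: 24 6-[(8Z,10R)-10-acetoxypentadec-8-en-1-yl]-2,4-dihydroxybenzoic acid
Conditions: NH4OAc (10 equiv), MeOH/H2O (4:1), rt
Reagents that add atoms: none
Why: Chemoselective methanolysis of aryl acetates under neutral ammonium acetate mediation: a phenoxide is a much better leaving group than an alkoxide (and the acetate ortho to the carboxyl group is further activated), so both aryl acetates should go while the secondary allylic acetate, the acid and the Z alkene remain.

## Compound list

1 | (R)-oct-1-yn-3-ol | CCCCC[C@H](C#C)O | starting material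
2 | (R)-3-(tert-butyldimethylsilyloxy)oct-1-yne | CCCCC[C@H](C#C)O[Si](C)(C)C(C)(C)C | intermediate
3 | 1,7-dibromoheptane | BrCCCCCCCBr | starting material
4 | [(3R)-3-(tert-butyldimethylsilyloxy)oct-1-yn-1-yl]lithium | CCCCC[C@H](C#C[Li])O[Si](C)(C)C(C)(C)C | intermediate
5 | (R)-1-bromo-10-(tert-butyldimethylsilyloxy)pentadec-8-yne | CCCCC[C@H](C#CCCCCCCCBr)O[Si](C)(C)C(C)(C)C | intermediate
6 | (8Z,10R)-1-bromo-10-(tert-butyldimethylsilyloxy)pentadec-8-ene | CCCCC[C@H](/C=C\CCCCCCCBr)O[Si](C)(C)C(C)(C)C | intermediate
7 | 3-ethoxycyclobut-2-en-1-one | CCOC1=CC(=O)C1 | starting material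
8 | [(8Z,10R)-10-(tert-butyldimethylsilyloxy)pentadec-8-en-1-yl]magnesium bromide | CCCCC[C@H](/C=C\CCCCCCC[Mg]Br)O[Si](C)(C)C(C)(C)C | intermediate
9 | 1-[(8Z,10R)-10-(tert-butyldimethylsilyloxy)pentadec-8-en-1-yl]-3-ethoxycyclobut-2-en-1-ol (formed as its bromomagnesium alkoxide; both epimers at the ring carbinol carbon) | CCCCC[C@H](/C=C\CCCCCCCC1(O)CC(OCC)=C1)O[Si](C)(C)C(C)(C)C | intermediate
10 | 3-[(8Z,10R)-10-(tert-butyldimethylsilyloxy)pentadec-8-en-1-yl]cyclobut-2-en-1-one | CCCCC[C@H](/C=C\CCCCCCCC1=CC(=O)C1)O[Si](C)(C)C(C)(C)C | intermediate
11 | acetylene (ethyne) | C#C | starting material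
12 | ethynyllithium (lithium acetylide) | [Li]C#C | intermediate
13 | lithium ethynolate | [Li]OC#C | intermediate
14 | (triisopropylsilyloxy)ethyne | C#CO[Si](C(C)C)(C(C)C)C(C)C | intermediate
15 | (11Z,13R)-13-(tert-butyldimethylsilyloxy)-3-methylideneoctadeca-1,11-dien-1-one | CCCCC[C@H](/C=C\CCCCCCCC(=C)C=C=O)O[Si](C)(C)C(C)(C)C | intermediate
16 | 4-[(10Z,12R)-12-(tert-butyldimethylsilyloxy)heptadeca-1,10-dien-2-yl]-3-(triisopropylsilyloxy)cyclobut-2-en-1-one (both epimers at ring C4) | CCCCC[C@H](/C=C\CCCCCCCC(=C)C1C(=O)C=C1O[Si](C(C)C)(C(C)C)C(C)C)O[Si](C)(C)C(C)(C)C | intermediate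
17 | (3E,13Z,15R)-15-(tert-butyldimethylsilyloxy)-5-methylidene-3-(triisopropylsilyloxy)icosa-1,3,13-trien-1-one | CCCCC[C@H](/C=C\CCCCCCCC(=C)/C=C(\C=C=O)O[Si](C(C)C)(C(C)C)C(C)C)O[Si](C)(C)C(C)(C)C | intermediate
18 | 5-[(8Z,10R)-10-(tert-butyldimethylsilyloxy)pentadec-8-en-1-yl]-3-(triisopropylsilyloxy)cyclohexa-2,4-dien-1-one | CCCCC[C@H](/C=C\CCCCCCCC1=CC(O[Si](C(C)C)(C(C)C)C(C)C)=CC(=O)C1)O[Si](C)(C)C(C)(C)C | intermediate
19 | 3-[(8Z,10R)-10-(tert-butyldimethylsilyloxy)pentadec-8-en-1-yl]-5-(triisopropylsilyloxy)phenol | CCCCC[C@H](/C=C\CCCCCCCc1cc(O)cc(O[Si](C(C)C)(C(C)C)C(C)C)c1)O[Si](C)(C)C(C)(C)C | intermediate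
20 | 5-[(8Z,10R)-10-hydroxypentadec-8-en-1-yl]benzene-1,3-diol | CCCCC[C@H](/C=C\CCCCCCCc1cc(O)cc(O)c1)O | intermediate
21 | 2,4-dihydroxy-6-[(8Z,10R)-10-hydroxypentadec-8-en-1-yl]benzoic acid | CCCCC[C@H](/C=C\CCCCCCCc1cc(O)cc(O)c1C(=O)O)O | intermediate
22 | acetic 2,4-diacetoxy-6-[(8Z,10R)-10-acetoxypentadec-8-en-1-yl]benzoic anhydride | CCCCC[C@H](/C=C\CCCCCCCc1cc(OC(C)=O)cc(OC(C)=O)c1C(=O)OC(C)=O)OC(C)=O | intermediate
23 | 2,4-diacetoxy-6-[(8Z,10R)-10-acetoxypentadec-8-en-1-yl]benzoic acid | CCCCC[C@H](/C=C\CCCCCCCc1cc(OC(C)=O)cc(OC(C)=O)c1C(=O)O)OC(C)=O | intermediate
24 | 6-[(8Z,10R)-10-acetoxypentadec-8-en-1-yl]-2,4-dihydroxybenzoic acid (CNP0288291.1) | CCCCC[C@H](/C=C\CCCCCCCc1cc(O)cc(O)c1C(=O)O)OC(C)=O | target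

## Step count and least certain steps

Total step count: 10. Longest linear sequence: 9 steps (steps 1–4 and 6–10); step 5 is a one-step branch.

**The key step (step 6).** The most likely failure is diversion of vinylketene 15 before it meets the alkyne: O-acylation of phenol already formed, or self-condensation. This becomes worse if the terminal ynol ether is used up by its own thermal isomerisation or oligomerisation; stalling at the vinylcyclobutenone stage is a lesser concern at 110 °C. The fallback gives up ring construction and buys the arene. It sets out from Grignard reagent 8, which is transmetalated with ZnBr2 to [(8Z,10R)-10-(tert-butyldimethylsilyloxy)pentadec-8-en-1-yl]zinc bromide F1. Negishi sp3–sp2 coupling (Pd(OAc)2, SPhos, THF) with 1-bromo-3,5-bis(tert-butyldimethylsilyloxy)benzene F2, made from commercial 5-bromobenzene-1,3-diol with TBSCl and imidazole, should give 1,3-bis(tert-butyldimethylsilyloxy)-5-[(8Z,10R)-10-(tert-butyldimethylsilyloxy)pentadec-8-en-1-yl]benzene F3. Fluoride treatment as in step 7 brings it back to the route at 20.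

**Step 5.** This is the least precedented preparation, because the parent ynol ether lacks the carbon substituent of the usual class members. What may go wrong is disproportionation of the monolithium acetylide to the insoluble dilithium species before oxidation is complete, silylation at carbon instead of oxygen, and loss of the fairly volatile product on isolation. The fallback changes the class of oxygenated alkyne and the way it is made. It sets out from 10. 2-(Trimethylsilyl)ethanol, KH and trichloroethene should give {2-[(E)-1,2-dichloroethenyloxy]ethyl}trimethylsilane F4. n-BuLi followed by methanol converts this to [2-(ethynyloxy)ethyl]trimethylsilane F5. The same thermal annulation with 10 (alkoxyethynes are established partners of this reaction) should give 3-[(8Z,10R)-10-(tert-butyldimethylsilyloxy)pentadec-8-en-1-yl]-5-[2-(trimethylsilyl)ethoxy]phenol F6. n-Bu4NF in DMF at 60 °C then removes the silyl ether and, by fluoride-induced β-elimination, the aryl ether, returning to the route at 20.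

**Step 8.** Attack at C3 between the two hydroxyl groups, incomplete conversion because the carboxylation is reversible, and decarboxylation during acidification are the risks. The fallback uses the differentiation of the two ring oxygens that the annulation provides; it sets out from 19 and comes back at 21. Magnesium-mediated ortho-formylation (MgCl2, Et3N, paraformaldehyde, THF, reflux) is expected to go to the ortho position that is para to the silyloxy group and away from the bulky silyl ether, that is C1, giving 2-hydroxy-6-[(8Z,10R)-10-(tert-butyldimethylsilyloxy)pentadec-8-en-1-yl]-4-(triisopropylsilyloxy)benzaldehyde F7. Pinnick oxidation (NaClO2, NaH2PO4, 2-methylbut-2-ene, t-BuOH/H2O) should give 2-hydroxy-6-[(8Z,10R)-10-(tert-butyldimethylsilyloxy)pentadec-8-en-1-yl]-4-(triisopropylsilyloxy)benzoic acid F8, and n-Bu4NF then gives 21.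

**Step 10.** The risk is imperfect discrimination: slow loss of the allylic acetate on long exposure, or incomplete cleavage of the aryl acetates, leading to mixtures. The fallback replaces "acylate everything, then deacylate selectively" by direct selective acylation. It sets out from 21 and returns at 24. Lipase-catalysed transesterification with vinyl acetate (immobilised Candida antarctica lipase B or Burkholderia cepacia lipase, t-BuOMe, 35 °C) acylates aliphatic but not phenolic hydroxyl groups; its uncertainty is the rate with a secondary alcohol flanked by two long substituents. This detour makes no compound outside the list (F0).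

## Further compounds

F1 | step 6 | [(8Z,10R)-10-(tert-butyldimethylsilyloxy)pentadec-8-en-1-yl]zinc bromide | CCCCC[C@H](/C=C\CCCCCCC[Zn]Br)O[Si](C)(C)C(C)(C)C
F2 | step 6 | 1-bromo-3,5-bis(tert-butyldimethylsilyloxy)benzene | Brc1cc(O[Si](C)(C)C(C)(C)C)cc(O[Si](C)(C)C(C)(C)C)c1
F3 | step 6 | 1,3-bis(tert-butyldimethylsilyloxy)-5-[(8Z,10R)-10-(tert-butyldimethylsilyloxy)pentadec-8-en-1-yl]benzene | CCCCC[C@H](/C=C\CCCCCCCc1cc(O[Si](C)(C)C(C)(C)C)cc(O[Si](C)(C)C(C)(C)C)c1)O[Si](C)(C)C(C)(C)C
F4 | step 5 | {2-[(E)-1,2-dichloroethenyloxy]ethyl}trimethylsilane | Cl/C=C(/Cl)OCC[Si](C)(C)C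
F5 | step 5 | [2-(ethynyloxy)ethyl]trimethylsilane | C#COCC[Si](C)(C)C
F6 | step 5 | 3-[(8Z,10R)-10-(tert-butyldimethylsilyloxy)pentadec-8-en-1-yl]-5-[2-(trimethylsilyl)ethoxy]phenol | CCCCC[C@H](/C=C\CCCCCCCc1cc(O)cc(OCC[Si](C)(C)C)c1)O[Si](C)(C)C(C)(C)C
F7 | step 8 | 2-hydroxy-6-[(8Z,10R)-10-(tert-butyldimethylsilyloxy)pentadec-8-en-1-yl]-4-(triisopropylsilyloxy)benzaldehyde | CCCCC[C@H](/C=C\CCCCCCCc1cc(O[Si](C(C)C)(C(C)C)C(C)C)cc(O)c1C=O)O[Si](C)(C)C(C)(C)C
F8 | step 8 | 2-hydroxy-6-[(8Z,10R)-10-(tert-butyldimethylsilyloxy)pentadec-8-en-1-yl]-4-(triisopropylsilyloxy)benzoic acid | CCCCC[C@H](/C=C\CCCCCCCc1cc(O[Si](C(C)C)(C(C)C)C(C)C)cc(O)c1C(=O)O)O[Si](C)(C)C(C)(C)C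
F0 | step 10 | none | none
A1 | alternative 1 | 2-(trimethylsilyl)ethyl 2-[(8Z,10R)-10-acetoxypentadec-8-en-1-yl]-4,6-dihydroxybenzoate | CCCCC[C@H](/C=C\CCCCCCCc1cc(O)cc(O)c1C(=O)OCC[Si](C)(C)C)OC(C)=O
A2 | alternative 1 | 2-(trimethylsilyl)ethyl (11Z,13R)-13-acetoxyoctadec-11-en-2-ynoate | CCCCC[C@H](/C=C\CCCCCCCC#CC(=O)OCC[Si](C)(C)C)OC(C)=O
A3 | alternative 1 | 2,2-dimethyl-6-methylidene-4-(trimethylsilyloxy)-6H-1,3-dioxine | C=C1C=C(O[Si](C)(C)C)OC(C)(C)O1
A4 | alternative 2 | allyl 2-[(9Z,11R)-1-(allyloxy)-11-(tert-butyldimethylsilyloxy)-1-oxohexadec-9-en-2-yl]-4,6-bis(methoxymethoxy)benzoate | CCCCC[C@H](/C=C\CCCCCCC(C(=O)OCC=C)c1cc(OCOC)cc(OCOC)c1C(=O)OCC=C)O[Si](C)(C)C(C)(C)C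
A5 | alternative 2 | 3,5-bis(methoxymethoxy)-2-(trimethylsilyl)phenyl trifluoromethanesulfonate | COCOc1cc(OCOC)c([Si](C)(C)C)c(OS(=O)(=O)C(F)(F)F)c1
A6 | alternative 2 | 3,5-bis(methoxymethoxy)benzyne | COCOC1=CC(OCOC)=CC#C1
A7 | alternative 2 | diallyl 2-[(7Z,9R)-9-(tert-butyldimethylsilyloxy)tetradec-7-en-1-yl]malonate | CCCCC[C@H](/C=C\CCCCCCC(C(=O)OCC=C)C(=O)OCC=C)O[Si](C)(C)C(C)(C)C
A8 | alternative 3 | 7-hydroxy-2,2-dimethyl-5-[(8Z,10R)-10-(tert-butyldimethylsilyloxy)pentadec-8-en-1-yl]-4H-1,3-benzodioxin-4-one | CCCCC[C@H](/C=C\CCCCCCCc1cc(O)cc2OC(C)(C)OC(=O)c12)O[Si](C)(C)C(C)(C)C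
A9 | alternative 3 | 6-[(12Z,14R)-14-(tert-butyldimethylsilyloxy)-2,4-dioxononadec-12-en-1-yl]-2,2-dimethyl-4H-1,3-dioxin-4-one | CCCCC[C@H](/C=C\CCCCCCCC(=O)CC(=O)CC1=CC(=O)OC(C)(C)O1)O[Si](C)(C)C(C)(C)C
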